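**Strategy**

Cembrane numbering is used: C1 carries the isopropyl group, C7 the acetate, the oxolane is O/C8–C11 and C12 is the carbinol. The plan exploits the C7–C12 segment: its four oxygen-bearing centres are those of an E,E-geraniol-type bis-epoxide inverted at C7 and C11. Double Sharpless epoxidation of 8-hydroxygeraniol gives an open-chain bis(epoxy alcohol); base then starts a Payne shift at C6/C7, and the C8 alkoxide released opens the C11–C12 epoxide 5-exo, forming the O–C11 bond. One operation closes the oxolane and a C6–C7 oxirane and fixes all four stereocentres. Both chain ends are then extended and joined through the isopropyl diene by Suzuki couplings.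

Key step: step 4

**Route**

Step 1
Reactants: 1 geranyl acetate
Product: 2 (2E,6E)-8-hydroxy-3,7-dimethylocta-2,6-dien-1-yl acetate
Conditions: SeO2 (cat.), t-BuOOH, salicylic acid (cat.), CH2Cl2, rt
Reagents that add atoms: tert-butyl hydroperoxide CC(C)(C)OO; selenium dioxide O=[Se]=O (catalytic oxygen carrier)
Why: Riley-type SeO2 allylic oxidation (ene reaction, then [2,3]-sigmatropic shift) should hydroxylate the E-methyl group of the electron-richer distal alkene, the allylic acetate deactivating the proximal one.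

Step 2
Reactants: 2 (2E,6E)-8-hydroxy-3,7-dimethylocta-2,6-dien-1-yl acetate
Product: 3 (2E,6E)-2,6-dimethylocta-2,6-diene-1,8-diol
Conditions: K2CO3 (cat.), MeOH, rt
Reagents that add atoms: none
Why: Base-catalysed transesterification (methanolysis of the acetate) should free the second allylic alcohol without touching the alkenes.

Step 3
Reactants: 3 (2E,6E)-2,6-dimethylocta-2,6-diene-1,8-diol
Product: 4 (2R,3R,6R,7R)-2,3:6,7-diepoxy-2,6-dimethyloctane-1,8-diol
Conditions: Ti(OiPr)4 (cat.), D-(−)-diethyl tartrate (cat.), t-BuOOH (anhydrous, isooctane), 4 Å molecular sieves, CH2Cl2, −20 °C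
Reagents that add atoms: tert-butyl hydroperoxide CC(C)(C)OO
Why: Sharpless asymmetric epoxidation: each allylic alcohol binds the titanium tartrate and should be epoxidised on the face dictated by D-(−)-tartrate, which sets C7, C8, C11 and C12 (all R) under reagent control, the double reaction raising the enantiomeric purity further.

Step 4
Reactants: 4 (2R,3R,6R,7R)-2,3:6,7-diepoxy-2,6-dimethyloctane-1,8-diol
Product: 6 (2R)-2-[(2S,5R)-5-methyl-5-[(2S)-oxiran-2-yl]oxolan-2-yl]propane-1,2-diol, via Payne-shifted terminal epoxide alkoxide 5 (not isolated)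
Conditions: 0.5 M aq. NaOH, t-BuOH, 0 °C to rt; neutralise at partial conversion if the oxirane starts to hydrolyse
Reagents that add atoms: none
Why: Deprotonation at the C6 hydroxyl sets off a Payne rearrangement in which the alkoxide attacks C7 of the neighbouring oxirane (3-exo-tet SN2), and the C8 alkoxide released then attacks C11 of the second oxirane (5-exo-tet SN2), forming the O–C11 bond before the C12 alkoxide is protonated. The closest known reaction type is the base-induced Payne rearrangement–epoxide-opening cascade of polyepoxy alcohols to oxolanes. Two rings close, the C6–C7 oxirane in 3-exo-tet mode and the oxolane in 5-exo-tet mode. C7 and C11 are set by inversion in the two SN2 displacements, while C8 and C12 keep the configuration written in by the Sharpless epoxidation, so the 2,5-cis oxolane with 7S,8R,11S,12R follows from the bis-epoxide alone. The step needs initiation from the C6 alkoxide and not the C13 alkoxide, and exo attack at C11 and not endo attack at C12; both are secured because the productive displacements occur at secondary carbons whereas the competing ones would be SN2 attacks at the fully substituted C12 or C8, and the neopentyl-like C7 shields the new oxirane from the C12 hydroxyl. The unfavourable Payne equilibrium should be drained by the irreversible oxolane closure.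

Step 5
Reactants: 6 (2R)-2-[(2S,5R)-5-methyl-5-[(2S)-oxiran-2-yl]oxolan-2-yl]propane-1,2-diol
Product: 7 (2R)-2-[(2S,5R)-5-[(1S)-1-hydroxypent-4-yn-1-yl]-5-methyloxolan-2-yl]propane-1,2-diol
Conditions: propargylmagnesium bromide (excess), Et2O, −78 °C to 0 °C; aq. NH4Cl
Reagents that add atoms: propargylmagnesium bromide C#CC[Mg]Br
Why: Grignard opening of a monosubstituted epoxide should occur by SN2 attack at the terminal C6, so C7 keeps its configuration and C3–C5 arrive as a terminal alkyne, the excess reagent covering the two hydroxyls.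

Step 6
Reactants: 7 (2R)-2-[(2S,5R)-5-[(1S)-1-hydroxypent-4-yn-1-yl]-5-methyloxolan-2-yl]propane-1,2-diol
Product: 9 (1S)-1-[(2R,5S)-2-methyl-5-[(2R)-2-methyloxiran-2-yl]oxolan-2-yl]pent-4-yn-1-ol, via primary tosylate 8 (not isolated)
Conditions: TsCl, Et3N, Bu2SnO (cat.), CH2Cl2, 0 °C; then K2CO3, MeOH, rt
Reagents that add atoms: none
Why: Stannylene-accelerated sulfonylation should select the primary hydroxyl of the 1,2-diol, and the C12 alkoxide then closes the oxirane by intramolecular Williamson displacement at C13, which leaves the C12 configuration untouched.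

Step 7
Reactants: 9 (1S)-1-[(2R,5S)-2-methyl-5-[(2R)-2-methyloxiran-2-yl]oxolan-2-yl]pent-4-yn-1-ol
Product: 10 (2R)-2-[(2S,5R)-5-[(1S)-1-hydroxypent-4-yn-1-yl]-5-methyloxolan-2-yl]but-3-en-2-ol
Conditions: Me3S+ I−, n-BuLi (excess ylide), THF, −10 °C to rt
Reagents that add atoms: trimethylsulfonium iodide C[S+](C)C.[I-]
Why: Sulfonium-ylide homologation of an epoxide (Corey–Chaykovsky-type ylide attack at the CH2 terminus C13, then ylide-mediated elimination of dimethyl sulfide) should give the one-carbon-extended tertiary allylic alcohol with C12 unchanged.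

Step 8
Reactants: 10 (2R)-2-[(2S,5R)-5-[(1S)-1-hydroxypent-4-yn-1-yl]-5-methyloxolan-2-yl]but-3-en-2-ol
Product: 12 (2R)-2-[(2S,5R)-5-[(1S,4E)-1-hydroxy-5-iodo-4-methylpent-4-en-1-yl]-5-methyloxolan-2-yl]but-3-en-2-ol, via alkenyl(dimethyl)alane 11 (not isolated)
Conditions: AlMe3 (excess), Cp2ZrCl2 (cat.), CH2Cl2, 0 °C to rt; then I2, THF, −30 °C; aq. potassium sodium tartrate
Reagents that add atoms: trimethylaluminium C[Al](C)C; iodine II
Why: Negishi zirconium-catalysed carboalumination adds methyl and aluminium syn across the terminal alkyne with methyl at C4, and iodinolysis with retention should give the E-alkenyl iodide, the hindered monosubstituted alkene reacting far more slowly.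

Step 9
Reactants: 13 3-methylbut-1-yne
Product: 15 2-[(1Z)-2-bromo-3-methylbut-1-en-1-yl]-4,4,5,5-tetramethyl-1,3,2-dioxaborolane, via alkenyldibromoborane 14 (not isolated)
Conditions: BBr3, CH2Cl2, −78 °C to rt; then pinacol, CH2Cl2, −78 °C to rt
Reagents that add atoms: boron tribromide BrB(Br)Br; pinacol CC(C)(O)C(C)(C)O
Why: Bromoboration of a terminal alkyne is a syn addition that places bromine on the internal carbon and boron on the terminal carbon, and esterification with pinacol should fix the Z-bromoalkenylboronate.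

Step 10
Reactants: 12 (2R)-2-[(2S,5R)-5-[(1S,4E)-1-hydroxy-5-iodo-4-methylpent-4-en-1-yl]-5-methyloxolan-2-yl]but-3-en-2-ol; 15 2-[(1Z)-2-bromo-3-methylbut-1-en-1-yl]-4,4,5,5-tetramethyl-1,3,2-dioxaborolane
Product: 16 (2R)-2-[(2S,5R)-5-[(1S,4E,6Z)-7-bromo-1-hydroxy-4,8-dimethylnona-4,6-dien-1-yl]-5-methyloxolan-2-yl]but-3-en-2-ol
Conditions: Pd(dppf)Cl2 (cat.), aq. K3PO4, THF, rt
Reagents that add atoms: none
Why: Suzuki–Miyaura coupling: zerovalent palladium should insert into the unhindered alkenyl C–I bond much faster than into the α-branched C–Br bond, and both partners couple with retention, so the C3=C4 alkene stays E and the bromine on C1 ends cis to C3.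

Step 11
Reactants: 16 (2R)-2-[(2S,5R)-5-[(1S,4E,6Z)-7-bromo-1-hydroxy-4,8-dimethylnona-4,6-dien-1-yl]-5-methyloxolan-2-yl]but-3-en-2-ol
Product: 18 (1E,3E,7S,8R,11S,12R)-8,11-epoxycembra-1,3-diene-7,12-diol, via B-alkyl-9-BBN borane 17 (not isolated)
Conditions: 9-BBN (excess), THF, rt; then slow addition to Pd(dppf)Cl2 (cat.), AsPh3, Cs2CO3, DMF/THF/H2O, 50 °C, high dilution
Reagents that add atoms: none
Why: Anti-Markovnikov hydroboration by 9-BBN should occur only at the monosubstituted alkene, and the intramolecular B-alkyl Suzuki–Miyaura coupling at the alkenyl bromide should close the 14-membered ring with retention, so C14 ends cis to C3 as in the target diene.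

Step 12
Reactants: 18 (1E,3E,7S,8R,11S,12R)-8,11-epoxycembra-1,3-diene-7,12-diol
Product: 19 CNP0199953.1, (1E,3E,7S,8R,11S,12R)-7-acetoxy-8,11-epoxycembra-1,3-dien-12-ol
Conditions: Ac2O, pyridine, DMAP (cat.), CH2Cl2, 0 °C to rt
Reagents that add atoms: acetic anhydride CC(=O)OC(C)=O
Why: DMAP-catalysed acylation should acetylate only the secondary C7 hydroxyl, the tertiary C12 hydroxyl being too hindered under these conditions.

**Compound list**

1 | geranyl acetate, (2E)-3,7-dimethylocta-2,6-dien-1-yl acetate | CC(C)=CCC/C(C)=C/COC(C)=O | starting material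
2 | (2E,6E)-8-hydroxy-3,7-dimethylocta-2,6-dien-1-yl acetate | OC/C(C)=C/CC/C(C)=C/COC(C)=O | intermediate
3 | (2E,6E)-2,6-dimethylocta-2,6-diene-1,8-diol | OC/C(C)=C/CC/C(C)=C/CO | intermediate
4 | (2R,3R,6R,7R)-2,3:6,7-diepoxy-2,6-dimethyloctane-1,8-diol | OC[C@H]1O[C@]1(C)CC[C@H]1O[C@]1(C)CO | intermediate
5 | (2R)-4-[(2R,3R)-3-(hydroxymethyl)-3-methyloxiran-2-yl]-2-[(2S)-oxiran-2-yl]butan-2-ol, present as its alkoxide (not isolated) | OC[C@@]1(C)O[C@@H]1CC[C@@](C)(O)[C@@H]1CO1 | intermediate
6 | (2R)-2-[(2S,5R)-5-methyl-5-[(2S)-oxiran-2-yl]oxolan-2-yl]propane-1,2-diol | OC[C@@](C)(O)[C@@H]1CC[C@@](C)(O1)[C@@H]1CO1 | intermediate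
7 | (2R)-2-[(2S,5R)-5-[(1S)-1-hydroxypent-4-yn-1-yl]-5-methyloxolan-2-yl]propane-1,2-diol | OC[C@@](C)(O)[C@@H]1CC[C@@](C)(O1)[C@@H](O)CCC#C | intermediate
8 | (2R)-2-hydroxy-2-[(2S,5R)-5-[(1S)-1-hydroxypent-4-yn-1-yl]-5-methyloxolan-2-yl]propyl 4-methylbenzenesulfonate (not isolated) | Cc1ccc(cc1)S(=O)(=O)OC[C@@](C)(O)[C@@H]1CC[C@@](C)(O1)[C@@H](O)CCC#C | intermediate
9 | (1S)-1-[(2R,5S)-2-methyl-5-[(2R)-2-methyloxiran-2-yl]oxolan-2-yl]pent-4-yn-1-ol | C1O[C@@]1(C)[C@@H]2CC[C@@](C)(O2)[C@@H](O)CCC#C | intermediate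
10 | (2R)-2-[(2S,5R)-5-[(1S)-1-hydroxypent-4-yn-1-yl]-5-methyloxolan-2-yl]but-3-en-2-ol | C=C[C@@](C)(O)[C@@H]1CC[C@@](C)(O1)[C@@H](O)CCC#C | intermediate
11 | (E)-alkenyl(dimethyl)alane from 10, hydroxyls drawn free but present as aluminium alkoxides (not isolated) | C=C[C@@](C)(O)[C@@H]1CC[C@@](C)(O1)[C@@H](O)CC/C(C)=C/[Al](C)C | intermediate
12 | (2R)-2-[(2S,5R)-5-[(1S,4E)-1-hydroxy-5-iodo-4-methylpent-4-en-1-yl]-5-methyloxolan-2-yl]but-3-en-2-ol | C=C[C@@](C)(O)[C@@H]1CC[C@@](C)(O1)[C@@H](O)CC/C(C)=C/I | intermediate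
13 | 3-methylbut-1-yne | CC(C)C#C | starting material
14 | dibromo[(1Z)-2-bromo-3-methylbut-1-en-1-yl]borane (not isolated) | CC(C)/C(Br)=C/B(Br)Br | intermediate
15 | 2-[(1Z)-2-bromo-3-methylbut-1-en-1-yl]-4,4,5,5-tetramethyl-1,3,2-dioxaborolane | CC(C)/C(Br)=C/B1OC(C)(C)C(C)(C)O1 | intermediate
16 | (2R)-2-[(2S,5R)-5-[(1S,4E,6Z)-7-bromo-1-hydroxy-4,8-dimethylnona-4,6-dien-1-yl]-5-methyloxolan-2-yl]but-3-en-2-ol | C=C[C@@](C)(O)[C@@H]1CC[C@@](C)(O1)[C@@H](O)CC/C(C)=C/C=C(\Br)C(C)C | intermediate
17 | B-alkyl-9-borabicyclo[3.3.1]nonane from 16, boron on C14 (not isolated) | C1CC2CCCC(C1)B2CC[C@@](C)(O)[C@@H]1CC[C@@](C)(O1)[C@@H](O)CC/C(C)=C/C=C(\Br)C(C)C | intermediate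
18 | (1E,3E,7S,8R,11S,12R)-8,11-epoxycembra-1,3-diene-7,12-diol | O[C@H]1CC/C(C)=C/C=C(/C(C)C)CC[C@@](C)(O)[C@@H]2CC[C@@]1(C)O2 | intermediate
19 | CNP0199953.1, (1E,3E,7S,8R,11S,12R)-7-acetoxy-8,11-epoxycembra-1,3-dien-12-ol | CC(=O)O[C@H]1CC/C(C)=C/C=C(/C(C)C)CC[C@@](C)(O)[C@@H]2CC[C@@]1(C)O2 | target

**Step count**

Total steps: 12. Longest linear sequence: 11 (steps 1–8 and 10–12); step 9 is a one-step side branch.

**Steps most likely to fail**

1. Step 4. The cascade may be initiated from the wrong end (a Payne shift at the C13 hydroxyl followed by attack on the other oxirane), or the new C6–C7 oxirane may be opened further by hydroxide or by oligomerisation. The fallback differentiates the two ends with a protecting group and sets out from 2. Sharpless epoxidation of 2 with D-(−)-diethyl tartrate should give (2E)-5-[(2R,3R)-3-(hydroxymethyl)-3-methyloxiran-2-yl]-3-methylpent-2-en-1-yl acetate F1. Silylation (TBSCl, imidazole) should give (2E)-5-[(2R,3R)-3-({[tert-butyl(dimethyl)silyl]oxy}methyl)-3-methyloxiran-2-yl]-3-methylpent-2-en-1-yl acetate F2. Methanolysis (K2CO3, MeOH) should give (2E)-5-[(2R,3R)-3-({[tert-butyl(dimethyl)silyl]oxy}methyl)-3-methyloxiran-2-yl]-3-methylpent-2-en-1-ol F3. A second Sharpless epoxidation should give [(2R,3R)-3-{2-[(2R,3R)-3-({[tert-butyl(dimethyl)silyl]oxy}methyl)-3-methyloxiran-2-yl]ethyl}-3-methyloxiran-2-yl]methanol F4. With only the C6 hydroxyl free, NaH in THF should then give (2R)-1-{[tert-butyl(dimethyl)silyl]oxy}-2-[(2S,5R)-5-methyl-5-[(2S)-oxiran-2-yl]oxolan-2-yl]propan-2-ol F5 by the same Payne/5-exo sequence under non-aqueous conditions. Bu4NF in THF removes the silyl group and the route is rejoined at 6.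

2. Step 11. Intermolecular coupling (oligomerisation), protodeboronation or β-hydride elimination of the alkylborane may outrun ring closure at the hindered alkenyl bromide. The fallback replaces the boron-based closure by a reductive one and sets out from 16. Hydroboration with 9-BBN followed by I2/NaOMe should give (2R)-2-[(2S,5R)-5-[(1S,4E,6Z)-7-bromo-1-hydroxy-4,8-dimethylnona-4,6-dien-1-yl]-5-methyloxolan-2-yl]-4-iodobutan-2-ol F6. Its primary iodide and alkenyl bromide are then joined by nickel-catalysed reductive cross-electrophile coupling (NiCl2(dme), 4,4′-di-tert-butyl-2,2′-bipyridine, Zn, NaI, DMA, high dilution), which tolerates free hydroxyls, and the route is rejoined at 18.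

3. Step 10. The bifunctional bromo-boronate may couple with itself, or oxidative addition into its own C–Br bond may erode the iodide-over-bromide selectivity. The fallback removes boron from the coupling and sets out from 10 and 15. Iododeboronation of 15 (I2, aq. NaOH, THF, retention) should give (1Z)-2-bromo-1-iodo-3-methylbut-1-ene F7. Alkyne 10 is carboaluminated as in step 8 to alane 11, which is transmetalated with ZnCl2 and coupled with F7 at its C–I bond under Pd(PPh3)4 catalysis (Negishi coupling), and the route is rejoined at 16 without passing through 12.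

Further compounds
F1 | step 4 | (2E)-5-[(2R,3R)-3-(hydroxymethyl)-3-methyloxiran-2-yl]-3-methylpent-2-en-1-yl acetate | OC[C@@]1(C)O[C@@H]1CC/C(C)=C/COC(C)=O
F2 | step 4 | (2E)-5-[(2R,3R)-3-({[tert-butyl(dimethyl)silyl]oxy}methyl)-3-methyloxiran-2-yl]-3-methylpent-2-en-1-yl acetate | CC(C)(C)[Si](C)(C)OC[C@@]1(C)O[C@@H]1CC/C(C)=C/COC(C)=O
F3 | step 4 | (2E)-5-[(2R,3R)-3-({[tert-butyl(dimethyl)silyl]oxy}methyl)-3-methyloxiran-2-yl]-3-methylpent-2-en-1-ol | CC(C)(C)[Si](C)(C)OC[C@@]1(C)O[C@@H]1CC/C(C)=C/CO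
F4 | step 4 | [(2R,3R)-3-{2-[(2R,3R)-3-({[tert-butyl(dimethyl)silyl]oxy}methyl)-3-methyloxiran-2-yl]ethyl}-3-methyloxiran-2-yl]methanol | CC(C)(C)[Si](C)(C)OC[C@@]1(C)O[C@@H]1CC[C@@]1(C)O[C@@H]1CO
F5 | step 4 | (2R)-1-{[tert-butyl(dimethyl)silyl]oxy}-2-[(2S,5R)-5-methyl-5-[(2S)-oxiran-2-yl]oxolan-2-yl]propan-2-ol | CC(C)(C)[Si](C)(C)OC[C@@](C)(O)[C@@H]1CC[C@@](C)(O1)[C@@H]1CO1
F6 | step 11 | (2R)-2-[(2S,5R)-5-[(1S,4E,6Z)-7-bromo-1-hydroxy-4,8-dimethylnona-4,6-dien-1-yl]-5-methyloxolan-2-yl]-4-iodobutan-2-ol | ICC[C@@](C)(O)[C@@H]1CC[C@@](C)(O1)[C@@H](O)CC/C(C)=C/C=C(\Br)C(C)C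
F7 | step 10 | (1Z)-2-bromo-1-iodo-3-methylbut-1-ene | CC(C)/C(Br)=C/I
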